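## Retrosynthetic overview

1. The target comes from global desilylation of its penta-silyl ether, which is made by C3–O acylation of the silyl-protected (2R,3R)-flavan-3-ol with silyl-protected ferulic acid.
2. The flavan-3-ol comes from the racemic flavan-3-one by asymmetric transfer hydrogenation with dynamic kinetic resolution, which sets C2 and C3 together. The ketone comes from a 3-nitroflavan by a Nef reaction.
3. The pyran ring is closed at C2–C3 by an internal redox reaction of an aryl benzyl ether that carries an ortho nitrovinyl group. The enabling feature is the C2–H bond of the flavan: it is benzylic on the p-methoxy B ring and α to O1, and it lies 1,5 to C4. C4 is a benzylic CH2 of the A ring, so it can be carried as the β-carbon of a nitroalkene. Hydride moves from C2 to C4, then nitronate carbon C3 joins oxocarbenium carbon C2.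
4. The nitroalkene comes from Henry condensation of a 2-benzyloxybenzaldehyde with nitromethane. The aldehyde comes from Mitsunobu etherification of a 2,4,6-trihydroxybenzaldehyde-derived phenol with a benzyl alcohol made from methyl 4-O-methylgallate. Rings A and B are bought; the pyran ring is the only ring formed.

Key step: step 6

## Remarks on the chemistry

- TIPS = triisopropylsilyl, TBS = tert-butyldimethylsilyl. Flavan numbering is used (O1, C2, C3, C4, C4a–C8a; B ring primed).
- The 3-nitroflavan and the flavan-3-one are racemic; their SMILES therefore carry no stereo marks.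
- Assumption: the (R,R)-TsDPEN–Ru catalyst is taken to deliver the 3R carbinol, on the usual model with the C2 side (aryl and O1) in the aryl pocket. If the first run shows the opposite sense, the mirror-image catalyst is used.
- Methyl 3,5-dihydroxy-4-methoxybenzoate is assumed to be commercially available.

## Route

Step 1
Reactants: 1 methyl 3,5-dihydroxy-4-methoxybenzoate
Product: 2 methyl 4-methoxy-3,5-bis(triisopropylsilyloxy)benzoate
Conditions: TIPSCl (2.4 equiv), imidazole (5 equiv), DMAP (cat.), DMF, 40 °C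
Reagents that add atoms: triisopropylsilyl chloride, CC(C)[Si](Cl)(C(C)C)C(C)C
Why: Standard phenol silylation; TIPS is chosen because it has no hydridic C–H next to oxygen, should survive the Lewis acid of step 6, and shields the B-ring positions ortho to the benzylic carbon.

Step 2
Reactants: 2 methyl 4-methoxy-3,5-bis(triisopropylsilyloxy)benzoate
Product: 3 [4-methoxy-3,5-bis(triisopropylsilyloxy)phenyl]methanol
Conditions: DIBAL-H (2.5 equiv), CH2Cl2, −78 to 0 °C; Rochelle salt work-up
Reagents that add atoms: none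
Why: Aluminium hydride reduction of an aryl ester to the benzylic alcohol, with aryl silyl ethers inert.

Step 3
Reactants: 4 2,4,6-trihydroxybenzaldehyde
Product: 5 2-hydroxy-4,6-bis(triisopropylsilyloxy)benzaldehyde
Conditions: TIPSCl (2.05 equiv), imidazole (4 equiv), CH2Cl2/DMF, 0 °C
Reagents that add atoms: triisopropylsilyl chloride, CC(C)[Si](Cl)(C(C)C)C(C)C
Why: Regioselective partial silylation: the 4-OH and one ortho OH react, while the last ortho OH is held by the hydrogen bond to the formyl group and should stay free with two equivalents of the bulky chloride.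

Step 4
Reactants: 3 [4-methoxy-3,5-bis(triisopropylsilyloxy)phenyl]methanol; 5 2-hydroxy-4,6-bis(triisopropylsilyloxy)benzaldehyde
Product: 6 2-{[4-methoxy-3,5-bis(triisopropylsilyloxy)phenyl]methoxy}-4,6-bis(triisopropylsilyloxy)benzaldehyde
Conditions: PPh3, DIAD, THF, 0 °C to rt
Reagents that add atoms: none
Why: Mitsunobu etherification of an acidic salicylaldehyde-type phenol with a primary benzylic alcohol; the neutral conditions avoid base-induced loss or migration of aryl silyl groups.

Step 5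
Reactants: 6 2-{[4-methoxy-3,5-bis(triisopropylsilyloxy)phenyl]methoxy}-4,6-bis(triisopropylsilyloxy)benzaldehyde; 7 nitromethane
Product: 8 1-{[4-methoxy-3,5-bis(triisopropylsilyloxy)phenyl]methoxy}-2-[(E)-2-nitroethenyl]-3,5-bis(triisopropylsilyloxy)benzene
Conditions: MeNO2 (solvent), NH4OAc (0.5 equiv), 90 °C
Reagents that add atoms: none
Why: Henry (nitroaldol) condensation with in situ dehydration, as is routine for 2,4,6-trialkoxybenzaldehydes; the conjugated E-nitroalkene is the thermodynamic product.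

Step 6
Reactants: 8 1-{[4-methoxy-3,5-bis(triisopropylsilyloxy)phenyl]methoxy}-2-[(E)-2-nitroethenyl]-3,5-bis(triisopropylsilyloxy)benzene
Product: 10 rac-2-[4-methoxy-3,5-bis(triisopropylsilyloxy)phenyl]-3-nitro-5,7-bis(triisopropylsilyloxy)chroman (protected 3-nitroflavan), via oxocarbenium–nitronate zwitterion 9 (not isolated)
Conditions: Sc(OTf)3 (20 mol %), ClCH2CH2Cl, 4 Å MS, 80 °C, 0.02 M
Reagents that add atoms: none
Why: Proposed new method: Sc(III) bound to the nitro group lowers the LUMO of the nitroalkene, so that the C2–H bond (benzylic, α to O1, held 1,5 to C4 by the arene) delivers hydride to C4 through a six-membered transition state and leaves zwitterion 9, whose nitronate carbon C3 then adds to the oxocarbenium carbon C2. The closest known reaction type is the Lewis-acid-catalysed [1,5]-hydride shift/cyclisation (internal redox) of 2-(benzyloxy)benzylidene malonates and barbiturates to 2-arylchromans; the nitroalkene acceptor and the nitronate terminus are the new elements. The pyran ring closes 6-endo-trig at the C2=O1 oxocarbenium by C-attack of the nitronate, since O-attack would need an eight-membered ring. C2 and C3 are both created here and are expected to be trans under thermodynamic control (C3–H is acidic), but neither needs control: C3 becomes sp2 in step 7 and C2 is reset in step 8, so 10 is carried on as the racemic mixture. The selectivity needed is hydride shift over Friedel–Crafts attack of the electron-rich rings on the activated nitroalkene and over ionisation of the benzyl ether; the OTIPS groups flanking every free arene position, the six-membered geometry of the hydride transfer, dilution and the mild Lewis acid should secure it.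

Step 7
Reactants: 10 rac-2-[4-methoxy-3,5-bis(triisopropylsilyloxy)phenyl]-3-nitro-5,7-bis(triisopropylsilyloxy)chroman
Product: 12 rac-2-[4-methoxy-3,5-bis(triisopropylsilyloxy)phenyl]-5,7-bis(triisopropylsilyloxy)chroman-3-one, via potassium nitronate 11 (not isolated)
Conditions: KOt-Bu (1.05 equiv), THF, −78 °C; then dimethyldioxirane (acetone solution), −78 to 0 °C
Reagents that add atoms: dimethyldioxirane, CC1(C)OO1
Why: Oxidative Nef reaction: the α-nitro C3–H is the most acidic proton, the nitronate is oxidised at carbon by the electrophilic dioxirane much faster than the aryl ethers, and loss of nitrite gives the ketone, in which C3 is sp2 and the labile C2 centre is racemic.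

Step 8
Reactants: 12 rac-2-[4-methoxy-3,5-bis(triisopropylsilyloxy)phenyl]-5,7-bis(triisopropylsilyloxy)chroman-3-one
Product: 13 (2R,3R)-2-[4-methoxy-3,5-bis(triisopropylsilyloxy)phenyl]-5,7-bis(triisopropylsilyloxy)chroman-3-ol
Conditions: RuCl[(R,R)-TsDPEN](p-cymene) (2 mol %), HCO2H/Et3N (3:2), EtOAc, 40 °C
Reagents that add atoms: none
Why: Noyori-type asymmetric transfer hydrogenation under dynamic kinetic resolution: C2–H is benzylic and α to both O1 and the C3 carbonyl, so the ketone enantiomers should interconvert through the enol faster than they are reduced, the catalyst reduces the (2R) ketone preferentially, and hydride enters anti to the 2-aryl group (as in hydride reductions of flavan-3-ones), which sets C3 as R and gives the 2,3-cis alcohol.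

Step 9
Reactants: 14 (E)-ferulic acid
Product: 16 (E)-3-[4-(tert-butyldimethylsilyloxy)-3-methoxyphenyl]prop-2-enoic acid, via silyl ester 15 (not isolated)
Conditions: TBSCl (2.3 equiv), imidazole (5 equiv), DMF, rt; then AcOH/THF/H2O, rt
Reagents that add atoms: tert-butyldimethylsilyl chloride, CC(C)(C)[Si](C)(C)Cl
Why: Bis-silylation followed by selective hydrolysis of the far more labile silyl ester leaves the phenol protected and the acid free; the E-alkene is untouched.

Step 10
Reactants: 13 (2R,3R)-2-[4-methoxy-3,5-bis(triisopropylsilyloxy)phenyl]-5,7-bis(triisopropylsilyloxy)chroman-3-ol; 16 (E)-3-[4-(tert-butyldimethylsilyloxy)-3-methoxyphenyl]prop-2-enoic acid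
Product: 17 (2R,3R)-2-[4-methoxy-3,5-bis(triisopropylsilyloxy)phenyl]-5,7-bis(triisopropylsilyloxy)chroman-3-yl (E)-3-[4-(tert-butyldimethylsilyloxy)-3-methoxyphenyl]prop-2-enoate
Conditions: DCC (1.5 equiv), DMAP (0.3 equiv), CH2Cl2, 0 °C to rt
Reagents that add atoms: none
Why: Steglich esterification of the secondary alcohol; the C3–O bond is not broken and the conditions are too mild to epimerise C2, so both stereocentres are retained.

Step 11
Reactants: 17 (2R,3R)-2-[4-methoxy-3,5-bis(triisopropylsilyloxy)phenyl]-5,7-bis(triisopropylsilyloxy)chroman-3-yl (E)-3-[4-(tert-butyldimethylsilyloxy)-3-methoxyphenyl]prop-2-enoate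
Product: 18 4'-O-methylepigallocatechin-3-O-ferulate
Conditions: TBAF (6 equiv), AcOH (6 equiv), THF, 0 °C to rt
Reagents that add atoms: none
Why: Fluoride cleavage of the five aryl silyl ethers buffered with acetic acid, so that phenoxides are protonated as they form and the cinnamate ester, the E-alkene and the C2/C3 stereocentres are left untouched.

## Compound list

1 | methyl 3,5-dihydroxy-4-methoxybenzoate | COC(=O)c1cc(O)c(OC)c(O)c1 | starting material
2 | methyl 4-methoxy-3,5-bis(triisopropylsilyloxy)benzoate | COC(=O)c1cc(O[Si](C(C)C)(C(C)C)C(C)C)c(OC)c(O[Si](C(C)C)(C(C)C)C(C)C)c1 | intermediate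
3 | [4-methoxy-3,5-bis(triisopropylsilyloxy)phenyl]methanol | OCc1cc(O[Si](C(C)C)(C(C)C)C(C)C)c(OC)c(O[Si](C(C)C)(C(C)C)C(C)C)c1 | intermediate
4 | 2,4,6-trihydroxybenzaldehyde | O=Cc1c(O)cc(O)cc1O | starting material
5 | 2-hydroxy-4,6-bis(triisopropylsilyloxy)benzaldehyde | O=Cc1c(O)cc(O[Si](C(C)C)(C(C)C)C(C)C)cc1O[Si](C(C)C)(C(C)C)C(C)C | intermediate
6 | 2-{[4-methoxy-3,5-bis(triisopropylsilyloxy)phenyl]methoxy}-4,6-bis(triisopropylsilyloxy)benzaldehyde | O=Cc1c(OCc2cc(O[Si](C(C)C)(C(C)C)C(C)C)c(OC)c(O[Si](C(C)C)(C(C)C)C(C)C)c2)cc(O[Si](C(C)C)(C(C)C)C(C)C)cc1O[Si](C(C)C)(C(C)C)C(C)C | intermediate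
7 | nitromethane | C[N+](=O)[O-] | starting material
8 | 1-{[4-methoxy-3,5-bis(triisopropylsilyloxy)phenyl]methoxy}-2-[(E)-2-nitroethenyl]-3,5-bis(triisopropylsilyloxy)benzene | O=[N+]([O-])/C=C/c1c(OCc2cc(O[Si](C(C)C)(C(C)C)C(C)C)c(OC)c(O[Si](C(C)C)(C(C)C)C(C)C)c2)cc(O[Si](C(C)C)(C(C)C)C(C)C)cc1O[Si](C(C)C)(C(C)C)C(C)C | intermediate
9 | oxocarbenium–nitronate zwitterion formed by 1,5-hydride shift (Sc-bound in the flask) | [O-][N+]([O-])=CCc1c([O+]=Cc2cc(O[Si](C(C)C)(C(C)C)C(C)C)c(OC)c(O[Si](C(C)C)(C(C)C)C(C)C)c2)cc(O[Si](C(C)C)(C(C)C)C(C)C)cc1O[Si](C(C)C)(C(C)C)C(C)C | intermediate (not isolated)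
10 | rac-2-[4-methoxy-3,5-bis(triisopropylsilyloxy)phenyl]-3-nitro-5,7-bis(triisopropylsilyloxy)chroman (racemate, both relative configurations, trans expected to predominate) | O=[N+]([O-])C1Cc2c(O[Si](C(C)C)(C(C)C)C(C)C)cc(O[Si](C(C)C)(C(C)C)C(C)C)cc2OC1c1cc(O[Si](C(C)C)(C(C)C)C(C)C)c(OC)c(O[Si](C(C)C)(C(C)C)C(C)C)c1 | intermediate
11 | potassium nitronate of 10 | [K+].[O-][N+]([O-])=C1Cc2c(O[Si](C(C)C)(C(C)C)C(C)C)cc(O[Si](C(C)C)(C(C)C)C(C)C)cc2OC1c1cc(O[Si](C(C)C)(C(C)C)C(C)C)c(OC)c(O[Si](C(C)C)(C(C)C)C(C)C)c1 | intermediate (not isolated)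
12 | rac-2-[4-methoxy-3,5-bis(triisopropylsilyloxy)phenyl]-5,7-bis(triisopropylsilyloxy)chroman-3-one (racemic, C2 labile) | O=C1Cc2c(O[Si](C(C)C)(C(C)C)C(C)C)cc(O[Si](C(C)C)(C(C)C)C(C)C)cc2OC1c1cc(O[Si](C(C)C)(C(C)C)C(C)C)c(OC)c(O[Si](C(C)C)(C(C)C)C(C)C)c1 | intermediate
13 | (2R,3R)-2-[4-methoxy-3,5-bis(triisopropylsilyloxy)phenyl]-5,7-bis(triisopropylsilyloxy)chroman-3-ol | O[C@@H]1Cc2c(O[Si](C(C)C)(C(C)C)C(C)C)cc(O[Si](C(C)C)(C(C)C)C(C)C)cc2O[C@@H]1c1cc(O[Si](C(C)C)(C(C)C)C(C)C)c(OC)c(O[Si](C(C)C)(C(C)C)C(C)C)c1 | intermediate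
14 | (E)-ferulic acid | COc1cc(/C=C/C(=O)O)ccc1O | starting material
15 | tert-butyldimethylsilyl (E)-3-[4-(tert-butyldimethylsilyloxy)-3-methoxyphenyl]prop-2-enoate | COc1cc(/C=C/C(=O)O[Si](C)(C)C(C)(C)C)ccc1O[Si](C)(C)C(C)(C)C | intermediate (not isolated)
16 | (E)-3-[4-(tert-butyldimethylsilyloxy)-3-methoxyphenyl]prop-2-enoic acid | COc1cc(/C=C/C(=O)O)ccc1O[Si](C)(C)C(C)(C)C | intermediate
17 | (2R,3R)-2-[4-methoxy-3,5-bis(triisopropylsilyloxy)phenyl]-5,7-bis(triisopropylsilyloxy)chroman-3-yl (E)-3-[4-(tert-butyldimethylsilyloxy)-3-methoxyphenyl]prop-2-enoate | COc1cc(/C=C/C(=O)O[C@@H]2Cc3c(O[Si](C(C)C)(C(C)C)C(C)C)cc(O[Si](C(C)C)(C(C)C)C(C)C)cc3O[C@@H]2c2cc(O[Si](C(C)C)(C(C)C)C(C)C)c(OC)c(O[Si](C(C)C)(C(C)C)C(C)C)c2)ccc1O[Si](C)(C)C(C)(C)C | intermediate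
18 | 4'-O-methylepigallocatechin-3-O-ferulate, (2R,3R) | COc1cc(/C=C/C(=O)O[C@@H]2Cc3c(O)cc(O)cc3O[C@@H]2c2cc(O)c(OC)c(O)c2)ccc1O | target

## Step count and risks

Total steps: 11. Longest linear sequence: 9 steps (steps 1, 2, 4, 5, 6, 7, 8, 10, 11).

**Step 6 (proposed new method).** The hydride transfer may be too slow, because the trioxygenated A ring lowers the electrophilicity of the nitroalkene and a nitro group binds the Lewis acid less well than a 1,3-dicarbonyl unit. Under forcing conditions, Friedel–Crafts oligomerisation or ionisation of the benzyl ether may then take over. The fallback uses known chemistry, sets out from 6 and returns at 12. Knoevenagel condensation of 6 with Meldrum's acid (cat. piperidine/AcOH, CH2Cl2, rt) would give the arylidene Meldrum's acid F1, a much stronger, chelating hydride acceptor of the kind on which the Lewis-acid-catalysed [1,5]-hydride shift/cyclisation of aryl benzyl ethers is established. Sc(OTf)3 in ClCH2CH2Cl at 80 °C should then close the same C2–C3 bond to give the spiro-chroman F2. Mild hydrolysis (LiOH, THF/H2O, 0 °C, cold acidification) would give the chroman-3,3-dicarboxylic acid F3. Oxidative bis-decarboxylation of this gem-diacid (Pb(OAc)4, pyridine, MeCN; or anodic oxidation followed by acetal hydrolysis) would give ketone 12.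

**Step 8.** Enolisation at C2 may be slower than reduction, which would carry the mismatched ketone enantiomer through to the wrong alcohol. Facial or enantiomer discrimination by the catalyst may be poor on this ketone class, or the sense of induction may be opposite to the one assumed. The ketone may also degrade in the amine-containing medium. The fallback sets out from 12 and returns at 13. L-Selectride (THF, −78 °C), which attacks flavan-3-ones anti to the 2-aryl group, would give the racemic cis alcohol F4. Steglich esterification with (S)-O-methylmandelic acid would give the diastereomeric esters, the (2R,3R) ester F5 and the (2S,3S) ester F6, to be separated by chromatography. DIBAL-H cleavage of F5 (CH2Cl2, −78 °C) returns 13.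

**Step 7.** The nitronate may undergo E1cB ring opening (retro-oxa-Michael loss of the O1 phenoxide) before it is oxidised. The dioxirane may over-oxidise the electron-rich rings, or the base may degrade the enolisable ketone as it forms. The fallback sets out from 10 and returns at 12. Nickel boride reduction (NiCl2·6H2O, NaBH4, MeOH/THF, 0 °C) avoids a carbanion at C3 and would give the 3-aminoflavan F7. Oxidative deamination of this primary amine with 3,5-di-tert-butyl-1,2-benzoquinone (MeOH/THF, then aqueous oxalic acid) would give ketone 12.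

## Further compounds

F1 | step 6 | 5-[(2-{[4-methoxy-3,5-bis(triisopropylsilyloxy)phenyl]methoxy}-4,6-bis(triisopropylsilyloxy)phenyl)methylidene]-2,2-dimethyl-1,3-dioxane-4,6-dione | CC1(C)OC(=O)C(=Cc2c(OCc3cc(O[Si](C(C)C)(C(C)C)C(C)C)c(OC)c(O[Si](C(C)C)(C(C)C)C(C)C)c3)cc(O[Si](C(C)C)(C(C)C)C(C)C)cc2O[Si](C(C)C)(C(C)C)C(C)C)C(=O)O1
F2 | step 6 | rac-spiro[chroman-3,5'-[1,3]dioxane]-4',6'-dione bearing 2',2'-dimethyl, 2-[4-methoxy-3,5-bis(triisopropylsilyloxy)phenyl] and 5,7-bis(triisopropylsilyloxy) groups | CC1(C)OC(=O)C2(Cc3c(O[Si](C(C)C)(C(C)C)C(C)C)cc(O[Si](C(C)C)(C(C)C)C(C)C)cc3OC2c2cc(O[Si](C(C)C)(C(C)C)C(C)C)c(OC)c(O[Si](C(C)C)(C(C)C)C(C)C)c2)C(=O)O1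
F3 | step 6 | rac-2-[4-methoxy-3,5-bis(triisopropylsilyloxy)phenyl]-5,7-bis(triisopropylsilyloxy)chroman-3,3-dicarboxylic acid | OC(=O)C1(C(=O)O)Cc2c(O[Si](C(C)C)(C(C)C)C(C)C)cc(O[Si](C(C)C)(C(C)C)C(C)C)cc2OC1c1cc(O[Si](C(C)C)(C(C)C)C(C)C)c(OC)c(O[Si](C(C)C)(C(C)C)C(C)C)c1
F4 | step 8 | rac-cis-2-[4-methoxy-3,5-bis(triisopropylsilyloxy)phenyl]-5,7-bis(triisopropylsilyloxy)chroman-3-ol (1:1 mixture of the 2R,3R and 2S,3S enantiomers) | O[C@@H]1Cc2c(O[Si](C(C)C)(C(C)C)C(C)C)cc(O[Si](C(C)C)(C(C)C)C(C)C)cc2O[C@@H]1c1cc(O[Si](C(C)C)(C(C)C)C(C)C)c(OC)c(O[Si](C(C)C)(C(C)C)C(C)C)c1.O[C@H]1Cc2c(O[Si](C(C)C)(C(C)C)C(C)C)cc(O[Si](C(C)C)(C(C)C)C(C)C)cc2O[C@H]1c1cc(O[Si](C(C)C)(C(C)C)C(C)C)c(OC)c(O[Si](C(C)C)(C(C)C)C(C)C)c1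
F5 | step 8 | (2R,3R)-2-[4-methoxy-3,5-bis(triisopropylsilyloxy)phenyl]-5,7-bis(triisopropylsilyloxy)chroman-3-yl (S)-2-methoxy-2-phenylacetate | CO[C@H](C(=O)O[C@@H]1Cc2c(O[Si](C(C)C)(C(C)C)C(C)C)cc(O[Si](C(C)C)(C(C)C)C(C)C)cc2O[C@@H]1c1cc(O[Si](C(C)C)(C(C)C)C(C)C)c(OC)c(O[Si](C(C)C)(C(C)C)C(C)C)c1)c1ccccc1
F6 | step 8 | (2S,3S)-2-[4-methoxy-3,5-bis(triisopropylsilyloxy)phenyl]-5,7-bis(triisopropylsilyloxy)chroman-3-yl (S)-2-methoxy-2-phenylacetate | CO[C@H](C(=O)O[C@H]1Cc2c(O[Si](C(C)C)(C(C)C)C(C)C)cc(O[Si](C(C)C)(C(C)C)C(C)C)cc2O[C@H]1c1cc(O[Si](C(C)C)(C(C)C)C(C)C)c(OC)c(O[Si](C(C)C)(C(C)C)C(C)C)c1)c1ccccc1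
F7 | step 7 | rac-2-[4-methoxy-3,5-bis(triisopropylsilyloxy)phenyl]-5,7-bis(triisopropylsilyloxy)chroman-3-amine | NC1Cc2c(O[Si](C(C)C)(C(C)C)C(C)C)cc(O[Si](C(C)C)(C(C)C)C(C)C)cc2OC1c1cc(O[Si](C(C)C)(C(C)C)C(C)C)c(OC)c(O[Si](C(C)C)(C(C)C)C(C)C)c1
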